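The five-membered oxygen ring is treated as a hydrogenated furan: the O1–C2(guaiacyl)–C3(CH2O) unit of the 2,3-dihydrobenzofuran is the C2=C3 bond of a planar 2-arylbenzofuran whose C3 carries a carboxylate. One catalyst-controlled hydrogenation of this tetrasubstituted heteroaromatic bond removes the furan aromaticity and sets C2 and, by syn addition, C3 as the cis ester. Because C3 lies alpha to the ester, it is afterwards equilibrated to trans. The precursor is a methyl 2-aryl-7-methoxybenzofuran-3-carboxylate with all hydroxyls silylated, built from an iodophenol, an arylalkyne and CO. Reduction, coumaroylation and desilylation finish the route.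

Key step: step 10

Assumption: the sense of induction of the chiral carbene ligand cannot be predicted with confidence for this substrate class. The ligand, SINpEt·HBF4 = 1,3-bis[1-(naphthalen-1-yl)ethyl]-4,5-dihydroimidazolium tetrafluoroborate, is to be used as the enantiomer that a trial run shows to be the one leading to the 2R series.

Step 1
Reactants: 1 dihydroconiferyl alcohol [4-(3-hydroxypropyl)-2-methoxyphenol]
Product: 2 4-(3-hydroxypropyl)-2-iodo-6-methoxyphenol
Conditions: NIS (1.0 equiv), p-TsOH·H2O (10 mol %), MeCN, 0 °C to rt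
Reagents that add atoms: N-iodosuccinimide, O=C1CCC(=O)N1I
Why: Electrophilic aromatic iodination; the free hydroxyl is the strongest director, its para position carries the side chain and one ortho position the methoxy group, so iodine should enter the remaining ortho position, as in the halogenation of other 4-alkylguaiacols.

Step 2
Reactants: 2 4-(3-hydroxypropyl)-2-iodo-6-methoxyphenol
Product: 3 4-[3-(tert-butyldimethylsilyloxy)propyl]-2-iodo-6-methoxyphenol
Conditions: TBSCl (1.05 equiv), imidazole (2 equiv), CH2Cl2, 0 °C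
Reagents that add atoms: tert-butyldimethylsilyl chloride, CC(C)(C)[Si](C)(C)Cl
Why: Chemoselective silylation; the unhindered primary alcohol reacts with TBSCl far faster than the phenol, which is now flanked by iodine and methoxy, so one equivalent should give the aliphatic silyl ether only (the reason for iodinating first).

Step 3
Reactants: 3 4-[3-(tert-butyldimethylsilyloxy)propyl]-2-iodo-6-methoxyphenol
Product: 4 4-[3-(tert-butyldimethylsilyloxy)propyl]-2-iodo-6-methoxyphenyl acetate
Conditions: Ac2O, Et3N, DMAP (cat.), CH2Cl2, 0 °C to rt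
Reagents that add atoms: acetic anhydride, CC(=O)OC(C)=O
Why: DMAP-catalysed acylation of the hindered phenol; the acetate keeps the phenol from closing onto the alkyne during the cross-coupling that follows.

Step 4
Reactants: 5 vanillin (4-hydroxy-3-methoxybenzaldehyde)
Product: 6 3-methoxy-4-(triisopropylsilyloxy)benzaldehyde
Conditions: TIPSCl, imidazole, DMF, rt
Reagents that add atoms: triisopropylsilyl chloride, CC(C)[Si](Cl)(C(C)C)C(C)C
Why: Standard silylation of a phenol; the bulky TIPS ether is chosen because it must withstand n-BuLi, amines, hydrazine, acetate-buffered methanol and hydride, and later blocks quinone methide formation at C2.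

Step 5
Reactants: 6 3-methoxy-4-(triisopropylsilyloxy)benzaldehyde
Product: 7 [4-(2,2-dibromovinyl)-2-methoxyphenoxy]triisopropylsilane
Conditions: CBr4, PPh3, Zn dust, CH2Cl2, rt (ylide formation); then 6, 0 °C to rt
Reagents that add atoms: carbon tetrabromide, BrC(Br)(Br)Br
Why: Corey–Fuchs dibromo-olefination, a Wittig reaction of Ph3P=CBr2 generated with zinc, which is neutral and leaves the aryl silyl ether alone.

Step 6
Reactants: 7 [4-(2,2-dibromovinyl)-2-methoxyphenoxy]triisopropylsilane
Product: 9 (4-ethynyl-2-methoxyphenoxy)triisopropylsilane, via lithium acetylide 8 (not isolated)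
Conditions: n-BuLi (2.1 equiv), THF, −78 °C to 0 °C; then H2O
Reagents that add atoms: none
Why: Second stage of the Corey–Fuchs homologation; bromine–lithium exchange, loss of LiBr with 1,2-shift (Fritsch–Buttenberg–Wiechell) and deprotonation give the acetylide, which water protonates to the terminal alkyne, while the aryl TIPS ether is inert to n-BuLi at −78 °C.

Step 7
Reactants: 4 4-[3-(tert-butyldimethylsilyloxy)propyl]-2-iodo-6-methoxyphenyl acetate; 9 (4-ethynyl-2-methoxyphenoxy)triisopropylsilane
Product: 10 4-[3-(tert-butyldimethylsilyloxy)propyl]-2-methoxy-6-{[3-methoxy-4-(triisopropylsilyloxy)phenyl]ethynyl}phenyl acetate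
Conditions: PdCl2(PPh3)2 (3 mol %), CuI (5 mol %), Et3N, THF, rt, degassed
Reagents that add atoms: none
Why: Sonogashira coupling of an aryl iodide with a terminal alkyne proceeds at room temperature; with the phenol acetylated and no heating, the product should stay at the diarylalkyne stage.

Step 8
Reactants: 10 4-[3-(tert-butyldimethylsilyloxy)propyl]-2-methoxy-6-{[3-methoxy-4-(triisopropylsilyloxy)phenyl]ethynyl}phenyl acetate
Product: 11 4-[3-(tert-butyldimethylsilyloxy)propyl]-2-methoxy-6-{[3-methoxy-4-(triisopropylsilyloxy)phenyl]ethynyl}phenol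
Conditions: N2H4·H2O (2 equiv), THF–MeCN, 0 °C to rt
Reagents that add atoms: none
Why: Hydrazinolysis cleaves the activated aryl acetate under nearly neutral, metal-free conditions, so both silyl ethers should survive and the liberated phenol should not cyclize.

Step 9
Reactants: 11 4-[3-(tert-butyldimethylsilyloxy)propyl]-2-methoxy-6-{[3-methoxy-4-(triisopropylsilyloxy)phenyl]ethynyl}phenol
Product: 12 methyl 5-[3-(tert-butyldimethylsilyloxy)propyl]-7-methoxy-2-[3-methoxy-4-(triisopropylsilyloxy)phenyl]benzofuran-3-carboxylate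
Conditions: PdCl2 (10 mol %), CuCl2 (3 equiv), NaOAc (3 equiv), CO (1 atm), MeOH, rt
Reagents that add atoms: carbon monoxide, [C-]#[O+]; methanol, CO
Why: Oxidative cyclization–methoxycarbonylation of an ortho-alkynylphenol; divalent palladium activates the alkyne for 5-endo-dig attack of the phenol oxygen (O1–C2 bond), the 3-benzofuranylpalladium formed inserts CO and is cleaved by methanol to the C3 methyl ester, CuCl2 returns zerovalent palladium to the divalent state, and NaOAc buffers the HCl so that the silyl ethers persist.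

Step 10
Reactants: 12 methyl 5-[3-(tert-butyldimethylsilyloxy)propyl]-7-methoxy-2-[3-methoxy-4-(triisopropylsilyloxy)phenyl]benzofuran-3-carboxylate
Product: 13 methyl (2R,3S)-5-[3-(tert-butyldimethylsilyloxy)propyl]-7-methoxy-2-[3-methoxy-4-(triisopropylsilyloxy)phenyl]-2,3-dihydrobenzofuran-3-carboxylate (cis)
Conditions: Ru(cod)(2-methylallyl)2 (5 mol %), SINpEt·HBF4 (10 mol %, antipode giving the 2R product), KOt-Bu (12 mol %), n-hexane, 70 °C (catalyst formation); then 12, H2 (60 bar), n-hexane–toluene, 40 °C
Reagents that add atoms: none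
Why: Proposed new method: enantioselective hydrogenation of the tetrasubstituted C2=C3 bond of a 2-arylbenzofuran-3-carboxylate; this bond has little aromatic stabilization and is also a polarized beta-aryl-beta-aryloxy acrylate, so the chiral ruthenium bis(carbene) hydride should bind one of its faces, transfer hydride to C2 and release the product by hydrogenolysis of the C3-bound (oxa-allyl) ruthenium species, both hydrogens arriving on the same face. The closest known reaction types are the asymmetric hydrogenation of 2-arylbenzofurans and of flavones (the same beta-aryl-beta-aryloxy enone pattern) with this Ru–carbene catalyst class, and the cis-selective Ru–bisphosphine hydrogenation of 2,3-disubstituted N-acylindoles. No ring is closed; the existing furan ring is only dearomatized to the 2,3-dihydrobenzofuran. C2 (R) is set by the chiral carbene ligands through enantioface discrimination, and C3 (S) follows from syn delivery of H2, which gives the cis ester. The step needs enantioface selectivity at C2 and chemoselectivity for the heteroaromatic bond over the two benzene rings: the flat 2-aryl group recognised by this catalyst class and the ester as a second contact point serve the first, the low aromaticity of the furan ring and the absence of any hydrogenolysable group (silyl ethers only) the second. Any leakage at C3 is harmless because that centre is equilibrated in step 11.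

Step 11
Reactants: 13 methyl (2R,3S)-5-[3-(tert-butyldimethylsilyloxy)propyl]-7-methoxy-2-[3-methoxy-4-(triisopropylsilyloxy)phenyl]-2,3-dihydrobenzofuran-3-carboxylate (cis)
Product: 14 methyl (2R,3R)-5-[3-(tert-butyldimethylsilyloxy)propyl]-7-methoxy-2-[3-methoxy-4-(triisopropylsilyloxy)phenyl]-2,3-dihydrobenzofuran-3-carboxylate (trans)
Conditions: DBU (0.5 equiv), toluene, 40 °C
Reagents that add atoms: none
Why: Thermodynamic epimerization alpha to the ester; the C3–H is benzylic and alpha to the carbonyl, so reversible deprotonation should drain the strained cis isomer into the trans ester, while C2 has no acidic hydrogen and its aryl oxygen is capped as the TIPS ether, so under these aprotic, weakly basic conditions neither quinone methide formation nor E1cB opening of the O1–C2 bond should disturb the 2R centre.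

Step 12
Reactants: 14 methyl (2R,3R)-5-[3-(tert-butyldimethylsilyloxy)propyl]-7-methoxy-2-[3-methoxy-4-(triisopropylsilyloxy)phenyl]-2,3-dihydrobenzofuran-3-carboxylate (trans)
Product: 15 {(2R,3S)-5-[3-(tert-butyldimethylsilyloxy)propyl]-7-methoxy-2-[3-methoxy-4-(triisopropylsilyloxy)phenyl]-2,3-dihydrobenzofuran-3-yl}methanol (trans)
Conditions: i-Bu2AlH (2.5 equiv), CH2Cl2, −78 °C to 0 °C; aq. potassium sodium tartrate
Reagents that add atoms: none
Why: Hydride reduction of the methyl ester to the primary alcohol at low temperature leaves the silyl ethers and both stereocentres untouched; C3 becomes 3S only through the change in CIP priorities.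

Step 13
Reactants: 16 (E)-p-coumaric acid
Product: 18 (E)-4-(tert-butyldimethylsilyloxy)cinnamic acid, via bis-silylated coumarate 17 (not isolated)
Conditions: TBSCl (2.3 equiv), imidazole (4.5 equiv), DMF, rt; then K2CO3 (0.2 equiv), THF–MeOH–H2O, 0 °C, 30 min
Reagents that add atoms: tert-butyldimethylsilyl chloride, CC(C)(C)[Si](C)(C)Cl
Why: Exhaustive silylation followed by selective hydrolysis of the silyl ester, which is far more labile than the aryl silyl ether, should give the phenol-protected acid with the E alkene untouched.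

Step 14
Reactants: 15 {(2R,3S)-5-[3-(tert-butyldimethylsilyloxy)propyl]-7-methoxy-2-[3-methoxy-4-(triisopropylsilyloxy)phenyl]-2,3-dihydrobenzofuran-3-yl}methanol; 18 (E)-4-(tert-butyldimethylsilyloxy)cinnamic acid
Product: 19 {(2R,3S)-5-[3-(tert-butyldimethylsilyloxy)propyl]-7-methoxy-2-[3-methoxy-4-(triisopropylsilyloxy)phenyl]-2,3-dihydrobenzofuran-3-yl}methyl (E)-4-(tert-butyldimethylsilyloxy)cinnamate
Conditions: DCC (1.2 equiv), DMAP (0.2 equiv), CH2Cl2, 0 °C to rt
Reagents that add atoms: none
Why: Steglich esterification; 15 has a single free hydroxyl and 18 no free phenol, so DCC/DMAP should give one ester under neutral conditions that leave the stereocentres and the E alkene alone.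

Step 15
Reactants: 19 {(2R,3S)-5-[3-(tert-butyldimethylsilyloxy)propyl]-7-methoxy-2-[3-methoxy-4-(triisopropylsilyloxy)phenyl]-2,3-dihydrobenzofuran-3-yl}methyl (E)-4-(tert-butyldimethylsilyloxy)cinnamate
Product: 20 CNP0202924.1, [(2R,3S)-2-(4-hydroxy-3-methoxyphenyl)-5-(3-hydroxypropyl)-7-methoxy-2,3-dihydrobenzofuran-3-yl]methyl (E)-3-(4-hydroxyphenyl)acrylate
Conditions: Bu4NF (4 equiv), AcOH (4 equiv), THF, 0 °C to rt
Reagents that add atoms: none
Why: Fluoride-induced desilylation removes the two aryl silyl ethers and the primary TBS ether in one operation; acetic acid keeps the medium near neutral, so the coumarate ester should be neither cleaved nor migrated and the freed para-hydroxyaryl group should not open the ring at C2 through a quinone methide.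

Compound list
1 | dihydroconiferyl alcohol, 4-(3-hydroxypropyl)-2-methoxyphenol | COc1cc(CCCO)ccc1O | starting material
2 | 4-(3-hydroxypropyl)-2-iodo-6-methoxyphenol | COc1cc(CCCO)cc(I)c1O | intermediate
3 | 4-[3-(tert-butyldimethylsilyloxy)propyl]-2-iodo-6-methoxyphenol | COc1cc(CCCO[Si](C)(C)C(C)(C)C)cc(I)c1O | intermediate
4 | 4-[3-(tert-butyldimethylsilyloxy)propyl]-2-iodo-6-methoxyphenyl acetate | COc1cc(CCCO[Si](C)(C)C(C)(C)C)cc(I)c1OC(C)=O | intermediate
5 | vanillin | COc1cc(C=O)ccc1O | starting material
6 | 3-methoxy-4-(triisopropylsilyloxy)benzaldehyde | COc1cc(C=O)ccc1O[Si](C(C)C)(C(C)C)C(C)C | intermediate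
7 | [4-(2,2-dibromovinyl)-2-methoxyphenoxy]triisopropylsilane | COc1cc(C=C(Br)Br)ccc1O[Si](C(C)C)(C(C)C)C(C)C | intermediate
8 | lithium [3-methoxy-4-(triisopropylsilyloxy)phenyl]acetylide | [Li]C#Cc1ccc(O[Si](C(C)C)(C(C)C)C(C)C)c(OC)c1 | intermediate (not isolated)
9 | (4-ethynyl-2-methoxyphenoxy)triisopropylsilane | COc1cc(C#C)ccc1O[Si](C(C)C)(C(C)C)C(C)C | intermediate
10 | 4-[3-(tert-butyldimethylsilyloxy)propyl]-2-methoxy-6-{[3-methoxy-4-(triisopropylsilyloxy)phenyl]ethynyl}phenyl acetate | COc1cc(CCCO[Si](C)(C)C(C)(C)C)cc(C#Cc2ccc(O[Si](C(C)C)(C(C)C)C(C)C)c(OC)c2)c1OC(C)=O | intermediate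
11 | 4-[3-(tert-butyldimethylsilyloxy)propyl]-2-methoxy-6-{[3-methoxy-4-(triisopropylsilyloxy)phenyl]ethynyl}phenol | COc1cc(CCCO[Si](C)(C)C(C)(C)C)cc(C#Cc2ccc(O[Si](C(C)C)(C(C)C)C(C)C)c(OC)c2)c1O | intermediate
12 | methyl 5-[3-(tert-butyldimethylsilyloxy)propyl]-7-methoxy-2-[3-methoxy-4-(triisopropylsilyloxy)phenyl]benzofuran-3-carboxylate | COC(=O)c1c(-c2ccc(O[Si](C(C)C)(C(C)C)C(C)C)c(OC)c2)oc2c(OC)cc(CCCO[Si](C)(C)C(C)(C)C)cc12 | intermediate
13 | methyl (2R,3S)-5-[3-(tert-butyldimethylsilyloxy)propyl]-7-methoxy-2-[3-methoxy-4-(triisopropylsilyloxy)phenyl]-2,3-dihydrobenzofuran-3-carboxylate (cis) | COc1cc([C@@H]2Oc3c(OC)cc(CCCO[Si](C)(C)C(C)(C)C)cc3[C@@H]2C(=O)OC)ccc1O[Si](C(C)C)(C(C)C)C(C)C | intermediate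
14 | methyl (2R,3R)-5-[3-(tert-butyldimethylsilyloxy)propyl]-7-methoxy-2-[3-methoxy-4-(triisopropylsilyloxy)phenyl]-2,3-dihydrobenzofuran-3-carboxylate (trans) | COc1cc([C@@H]2Oc3c(OC)cc(CCCO[Si](C)(C)C(C)(C)C)cc3[C@H]2C(=O)OC)ccc1O[Si](C(C)C)(C(C)C)C(C)C | intermediate
15 | {(2R,3S)-5-[3-(tert-butyldimethylsilyloxy)propyl]-7-methoxy-2-[3-methoxy-4-(triisopropylsilyloxy)phenyl]-2,3-dihydrobenzofuran-3-yl}methanol (trans) | COc1cc([C@@H]2Oc3c(OC)cc(CCCO[Si](C)(C)C(C)(C)C)cc3[C@H]2CO)ccc1O[Si](C(C)C)(C(C)C)C(C)C | intermediate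
16 | (E)-p-coumaric acid | OC(=O)/C=C/c1ccc(O)cc1 | starting material
17 | tert-butyldimethylsilyl (E)-4-(tert-butyldimethylsilyloxy)cinnamate | CC(C)(C)[Si](C)(C)OC(=O)/C=C/c1ccc(O[Si](C)(C)C(C)(C)C)cc1 | intermediate (not isolated)
18 | (E)-4-(tert-butyldimethylsilyloxy)cinnamic acid | OC(=O)/C=C/c1ccc(O[Si](C)(C)C(C)(C)C)cc1 | intermediate
19 | {(2R,3S)-5-[3-(tert-butyldimethylsilyloxy)propyl]-7-methoxy-2-[3-methoxy-4-(triisopropylsilyloxy)phenyl]-2,3-dihydrobenzofuran-3-yl}methyl (E)-4-(tert-butyldimethylsilyloxy)cinnamate | COc1cc([C@@H]2Oc3c(OC)cc(CCCO[Si](C)(C)C(C)(C)C)cc3[C@H]2COC(=O)/C=C/c2ccc(O[Si](C)(C)C(C)(C)C)cc2)ccc1O[Si](C(C)C)(C(C)C)C(C)C | intermediate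
20 | CNP0202924.1, [(2R,3S)-2-(4-hydroxy-3-methoxyphenyl)-5-(3-hydroxypropyl)-7-methoxy-2,3-dihydrobenzofuran-3-yl]methyl (E)-3-(4-hydroxyphenyl)acrylate | COc1cc([C@@H]2Oc3c(OC)cc(CCCO)cc3[C@H]2COC(=O)/C=C/c2ccc(O)cc2)ccc1O | target

Total step count: 15. Longest linear sequence: 11 steps (1 to 20 through steps 1, 2, 3, 7, 8, 9, 10, 11, 12, 14, 15; the branch from vanillin 5 is equally long).

Steps most likely to fail

Step 10 (carries the label Proposed new method). The ester-bearing, tetrasubstituted furan bond may take up hydrogen too slowly, or the catalyst may discriminate its two faces poorly, leaving conversion or enantiomeric purity insufficient. The fallback is known chemistry and sets out from 12. Dissolving-metal conjugate reduction with Mg turnings in MeOH–THF (0 °C to rt) converts benzofuran-3-carboxylates into the thermodynamically preferred trans-2,3-dihydro esters. It should give 14 as a racemate, that is, together with its mirror image methyl (2S,3S)-5-[3-(tert-butyldimethylsilyloxy)propyl]-7-methoxy-2-[3-methoxy-4-(triisopropylsilyloxy)phenyl]-2,3-dihydrobenzofuran-3-carboxylate F1. Preparative chromatography on a chiral stationary phase removes this enantiomer, and the route is rejoined at 14, so steps 10 and 11 are both bypassed.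

Step 11. The epimerization may stall at an equilibrium mixture, or the ester enolate may expel the O1 phenoxide (E1cB ring opening) and re-close, eroding the C2 configuration. The fallback sets out from 13 and moves the epimerization to the aldehyde oxidation level, where a much weaker base suffices. Reduction with i-Bu2AlH (CH2Cl2, −78 °C to 0 °C) should give the cis alcohol {(2R,3R)-5-[3-(tert-butyldimethylsilyloxy)propyl]-7-methoxy-2-[3-methoxy-4-(triisopropylsilyloxy)phenyl]-2,3-dihydrobenzofuran-3-yl}methanol F2. Oxidation with Dess–Martin periodinane (NaHCO3, CH2Cl2, 0 °C) should give the cis aldehyde (2R,3S)-5-[3-(tert-butyldimethylsilyloxy)propyl]-7-methoxy-2-[3-methoxy-4-(triisopropylsilyloxy)phenyl]-2,3-dihydrobenzofuran-3-carbaldehyde F3. Equilibration with Et3N in CH2Cl2 at 0 °C should give the trans aldehyde (2R,3R)-5-[3-(tert-butyldimethylsilyloxy)propyl]-7-methoxy-2-[3-methoxy-4-(triisopropylsilyloxy)phenyl]-2,3-dihydrobenzofuran-3-carbaldehyde F4. Reduction with NaBH4 (MeOH–THF, 0 °C) then rejoins the route at 15.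

Step 9. Protonolysis of the 3-benzofuranyl–palladium intermediate may outrun CO insertion, giving cycloisomerization without the ester carbon, or the copper chloride medium may strip a silyl ether. The fallback sets out from 11. Iodocyclization with I2 and NaHCO3 in MeCN at rt (5-endo-dig closure triggered by an iodonium ion) should give the 3-iodobenzofuran tert-butyl(3-{3-iodo-7-methoxy-2-[3-methoxy-4-(triisopropylsilyloxy)phenyl]benzofuran-5-yl}propoxy)dimethylsilane F5. Methoxycarbonylation of its C3–I bond with PdCl2(dppf) (cat.), CO (1 atm), Et3N, MeOH–DMF, 70 °C then rejoins the route at 12.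

Further compounds
F1 | step 10 | methyl (2S,3S)-5-[3-(tert-butyldimethylsilyloxy)propyl]-7-methoxy-2-[3-methoxy-4-(triisopropylsilyloxy)phenyl]-2,3-dihydrobenzofuran-3-carboxylate | COc1cc([C@H]2Oc3c(OC)cc(CCCO[Si](C)(C)C(C)(C)C)cc3[C@@H]2C(=O)OC)ccc1O[Si](C(C)C)(C(C)C)C(C)C
F2 | step 11 | {(2R,3R)-5-[3-(tert-butyldimethylsilyloxy)propyl]-7-methoxy-2-[3-methoxy-4-(triisopropylsilyloxy)phenyl]-2,3-dihydrobenzofuran-3-yl}methanol | COc1cc([C@@H]2Oc3c(OC)cc(CCCO[Si](C)(C)C(C)(C)C)cc3[C@@H]2CO)ccc1O[Si](C(C)C)(C(C)C)C(C)C
F3 | step 11 | (2R,3S)-5-[3-(tert-butyldimethylsilyloxy)propyl]-7-methoxy-2-[3-methoxy-4-(triisopropylsilyloxy)phenyl]-2,3-dihydrobenzofuran-3-carbaldehyde | COc1cc([C@@H]2Oc3c(OC)cc(CCCO[Si](C)(C)C(C)(C)C)cc3[C@@H]2C=O)ccc1O[Si](C(C)C)(C(C)C)C(C)C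
F4 | step 11 | (2R,3R)-5-[3-(tert-butyldimethylsilyloxy)propyl]-7-methoxy-2-[3-methoxy-4-(triisopropylsilyloxy)phenyl]-2,3-dihydrobenzofuran-3-carbaldehyde | COc1cc([C@@H]2Oc3c(OC)cc(CCCO[Si](C)(C)C(C)(C)C)cc3[C@H]2C=O)ccc1O[Si](C(C)C)(C(C)C)C(C)C
F5 | step 9 | tert-butyl(3-{3-iodo-7-methoxy-2-[3-methoxy-4-(triisopropylsilyloxy)phenyl]benzofuran-5-yl}propoxy)dimethylsilane | Ic1c(-c2ccc(O[Si](C(C)C)(C(C)C)C(C)C)c(OC)c2)oc2c(OC)cc(CCCO[Si](C)(C)C(C)(C)C)cc12
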